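**Retrosynthetic overview**

1. Feature: in each cyclohexane, C1 (quaternary, methyl and acyl) and C6 (CHOH) are the alpha and beta carbons of a beta-hydroxy ketone, and C5 carries the Z alkylidene. Both C6 centres are R, so the rings differ only at C1. The two prenyl ketones are made last from aldehydes (allyl Grignard addition, cross-metathesis, oxidation).
2. The central CH2–CH2 bond is cut into a ring B allyl sulfone and a ring A allyl bromide (alkylation, then reductive desulfonylation). In both halves the C1-CH2OH/C6-OH pair is a p-methoxybenzylidene acetal, later opened to C6-OPMB and CH2OH.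
3. Each ring comes from the same acyclic (Z)-enal dialdehyde 16 by an amine-catalysed 6-enolexo aldol that forms the C1–C6 bond. The C6 oxygen is expected to come out axial and cis to formyl, because an equatorial oxygen would eclipse the Z CH2OTBS arm. The two catalyst enantiomers therefore give enantiomers 17 and 18: 18 is ring B as it stands, and 17 has C1 of ring A with C6 to be reset by oxidation and hydroxyl-directed reduction.
4. Dialdehyde 16 is built from methallyl Grignard and 1-bromo-3-chloropropane, then a phosphonium salt, iodo-ylide olefination with silyloxyacetaldehyde (Z iodoalkene), hydroboration, lithiation–formylation and oxidation.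
5. Order of ring formation: ring A (step 7) and ring B (step 8) are closed separately and joined in step 20.

Key step: step 7

Remark on the chemistry: monocyclic compounds are numbered C1 (quaternary), C2–C4, C5 (alkylidene), C6 (carbinol); the enantiomers of the threonine catalyst in steps 7 and 8 are the ones that give the configurations drawn.

**Route**

Step 1
Reactants: 1 2-methylallylmagnesium chloride; 2 1-bromo-3-chloropropane
Product: 3 6-chloro-2-methylhex-1-ene
Conditions: THF, 0 °C to reflux (2 in excess)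
Reagents that add atoms: none
Why: SN2 coupling of an allylic Grignard reagent at the C–Br end of the dihalide, the C–Cl end being much slower, as in the standard preparation of 6-chloro-1-hexene.

Step 2
Reactants: 3 6-chloro-2-methylhex-1-ene
Product: 5 (5-methylhex-5-en-1-yl)triphenylphosphonium iodide, via 6-iodo-2-methylhex-1-ene 4 (not isolated)
Conditions: NaI, PPh3, MeCN, reflux
Reagents that add atoms: sodium iodide [Na+].[I-]; triphenylphosphine c1ccc(cc1)P(c1ccccc1)c1ccccc1
Why: Finkelstein exchange to the iodide followed in the same pot by SN2 quaternisation of the phosphine.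

Step 3
Reactants: 5 (5-methylhex-5-en-1-yl)triphenylphosphonium iodide; 6 (tert-butyldimethylsilyloxy)acetaldehyde
Product: 10 tert-butyl{[(2Z)-3-iodo-7-methylocta-2,7-dien-1-yl]oxy}dimethylsilane, via phosphonium ylide 7 (not isolated), via alpha-iodophosphonium iodide 8 (not isolated), via alpha-iodo ylide 9 (not isolated)
Conditions: NaN(SiMe3)2, THF, 0 °C; I2, −78 °C; NaN(SiMe3)2, −78 to −20 °C; then 6, −78 °C to rt
Reagents that add atoms: iodine II
Why: Stork–Zhao-type Wittig olefination with an alpha-iodo ylide, which under kinetic control places iodine cis to the aldehyde-derived CH2OTBS group, that is the Z iodoalkene.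

Step 4
Reactants: 10 tert-butyl{[(2Z)-3-iodo-7-methylocta-2,7-dien-1-yl]oxy}dimethylsilane
Product: 12 (6Z)-8-(tert-butyldimethylsilyloxy)-6-iodo-2-methyloct-6-en-1-ol (racemic at C2), via B-alkyl-9-borabicyclononane 11 (not isolated)
Conditions: 9-BBN, THF, 0 °C to rt; then NaOH, H2O2, 0 °C
Reagents that add atoms: hydrogen peroxide OO
Why: Brown hydroboration–oxidation; 9-BBN takes the 1,1-disubstituted alkene much faster than the trisubstituted iodoalkene and puts boron on the terminal carbon, and the racemic centre formed here is erased in steps 7 and 8.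

Step 5
Reactants: 12 (6Z)-8-(tert-butyldimethylsilyloxy)-6-iodo-2-methyloct-6-en-1-ol
Product: 15 (2Z)-4-(tert-butyldimethylsilyloxy)-2-(5-hydroxy-4-methylpentyl)but-2-enal (racemic), via lithium alkoxide 13 (not isolated), via alkoxide vinyllithium 14 (not isolated)
Conditions: MeLi (1.0 equiv), Et2O, −78 °C; t-BuLi (2.1 equiv), −78 °C; DMF, −78 °C; then H2O
Reagents that add atoms: N,N-dimethylformamide CN(C)C=O
Why: Deprotonation, iodine–lithium exchange with retention of alkene geometry and Bouveault formylation; trapping at −78 °C in ether should outrun 1,4-migration of the cis silyl group from oxygen to carbon.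

Step 6
Reactants: 15 (2Z)-4-(tert-butyldimethylsilyloxy)-2-(5-hydroxy-4-methylpentyl)but-2-enal
Product: 16 (6Z)-6-formyl-2-methyl-8-(tert-butyldimethylsilyloxy)oct-6-enal (racemic at C2)
Conditions: Dess–Martin periodinane, NaHCO3, CH2Cl2, 0 °C
Reagents that add atoms: none
Why: Dess–Martin oxidation under buffered, non-basic conditions that leave the Z enal and the silyl ether untouched.

Step 7
Reactants: 16 (6Z)-6-formyl-2-methyl-8-(tert-butyldimethylsilyloxy)oct-6-enal
Product: 17 (1R,6S)-5-[(Z)-2-(tert-butyldimethylsilyloxy)ethylidene]-6-hydroxy-1-methylcyclohexane-1-carbaldehyde (ring A skeleton; hydroxyl cis to formyl and trans to methyl)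
Conditions: O-tert-butylthreonine (20 mol %, its enantiomer chosen for (1R,6S)-17), DMF, 4 °C
Reagents that add atoms: none
Why: The amino acid condenses with the saturated aldehyde only (the alpha-substituted enal is slow to form an iminium ion), the C2 centre of 16 disappears in the enamine, and the enamine carbon adds to the enal C=O while the carboxylic acid hydrogen-bonds that oxygen; the closest known reactions are the amino-acid-catalysed 6-enolexo aldolisation of heptanedials and amine-catalysed aldols of alpha,alpha-dialkyl aldehydes. Ring A closes 6-enolexo-exo-trig through a chair. C1 is set by the catalyst, which fixes the enamine face that meets the hydrogen-bonded carbonyl. C6 is set by the chair: an equatorial C6–O bond would eclipse the Z CH2OTBS arm (allylic 1,3-strain), so the oxygen should go axial, and an axial oxygen that stays gauche to the enamine carbon for the hydrogen bond ends cis to formyl and trans to methyl. The step needs 1,2- and not 1,4-addition, which the three-carbon tether secures (exo chair against an endo attack on a trisubstituted carbon), and it needs the Z alkene to survive, which the reluctance of the branched enal to form a dienamine should allow. C1 of 17 is that of ring A; its C6 hydroxyl is on the other side and is reset in steps 10 and 11.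

Step 8
Reactants: 16 (6Z)-6-formyl-2-methyl-8-(tert-butyldimethylsilyloxy)oct-6-enal
Product: 18 (1S,6R)-5-[(Z)-2-(tert-butyldimethylsilyloxy)ethylidene]-6-hydroxy-1-methylcyclohexane-1-carbaldehyde (enantiomer of 17; the ring B aldehyde)
Conditions: O-tert-butylthreonine (20 mol %, its enantiomer chosen for (1S,6R)-18), DMF, 4 °C
Reagents that add atoms: none
Why: The same enamine 6-enolexo aldol with the mirror-image catalyst should give the enantiomer of 17, whose C1 and axial C6 hydroxyl (cis to formyl, trans to methyl) are both those of ring B.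

Step 9
Reactants: 17 ring A series hydroxy aldehyde
Product: 19 (1S,6S)-5-[(Z)-2-(tert-butyldimethylsilyloxy)ethylidene]-1-(hydroxymethyl)-1-methylcyclohexan-6-ol (geometry of 17)
Conditions: NaBH4, MeOH, 0 °C
Reagents that add atoms: none
Why: Borohydride reduction of the aldehyde, which touches no stereocentre and removes the retro-aldol risk; the C1 label changes only because CH2OH ranks below C6.

Step 10
Reactants: 19 cis diol of the ring A series
Product: 20 (1S)-5-[(Z)-2-(tert-butyldimethylsilyloxy)ethylidene]-1-(hydroxymethyl)-1-methylcyclohexan-6-one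
Conditions: MnO2, CH2Cl2, rt
Reagents that add atoms: none
Why: MnO2 oxidises only the allylic C6 alcohol and leaves the saturated primary alcohol, so the C6 centre is erased while C1 and the Z alkene stay.

Step 11
Reactants: 20 hydroxymethyl enone
Product: 21 (1S,6R)-5-[(Z)-2-(tert-butyldimethylsilyloxy)ethylidene]-1-(hydroxymethyl)-1-methylcyclohexan-6-ol (hydroxyl cis to methyl; ring A)
Conditions: Me4NBH(OAc)3, MeCN/AcOH, −30 °C
Reagents that add atoms: none
Why: Saksena–Evans reduction: the primary hydroxyl binds the acetoxyborohydride and delivers hydride to the ketone face on its own side, so the new C6 hydroxyl ends trans to CH2OH and cis to methyl, again axial.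

Step 12
Reactants: 21 ring A diol
Product: 22 (2S,4aS,8aR,8Z)-8-[2-(tert-butyldimethylsilyloxy)ethylidene]-2-(4-methoxyphenyl)-4a-methylhexahydro-4H-benzo[d][1,3]dioxine (trans-fused; aryl equatorial)
Conditions: 4-methoxybenzaldehyde dimethyl acetal, PPTS (cat.), 5 Å sieves, CH2Cl2, rt
Reagents that add atoms: 4-methoxybenzaldehyde dimethyl acetal COc1ccc(cc1)C(OC)OC
Why: Acid-catalysed transacetalisation to the six-membered p-methoxybenzylidene acetal, which masks both hydroxyls in one step and later tells them apart.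

Step 13
Reactants: 22 ring A silyl ether acetal
Product: 23 (2Z)-2-[(2S,4aS,8aR)-2-(4-methoxyphenyl)-4a-methylhexahydro-4H-benzo[d][1,3]dioxin-8-ylidene]ethanol
Conditions: TBAF, THF, 0 °C
Reagents that add atoms: none
Why: Fluoride cleavage of the primary silyl ether, to which the acetal is inert.

Step 14
Reactants: 23 ring A allylic alcohol
Product: 24 (2S,4aS,8aR,8Z)-8-(2-bromoethylidene)-2-(4-methoxyphenyl)-4a-methylhexahydro-4H-benzo[d][1,3]dioxine
Conditions: CBr4, PPh3, 2,6-lutidine, CH2Cl2, −20 °C
Reagents that add atoms: carbon tetrabromide BrC(Br)(Br)Br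
Why: Appel bromination, a neutral SN2 process at the primary allylic carbon that keeps the Z geometry; the C6 oxygen is tied in the acetal and cannot close a dihydrofuran.

Step 15
Reactants: 18 ring B hydroxy aldehyde
Product: 25 (1R,6R)-5-[(Z)-2-(tert-butyldimethylsilyloxy)ethylidene]-1-(hydroxymethyl)-1-methylcyclohexan-6-ol (enantiomer of 19; hydroxyl cis to CH2OH; ring B)
Conditions: NaBH4, MeOH, 0 °C
Reagents that add atoms: none
Why: Borohydride reduction of the aldehyde without change at C1 or C6.

Step 16
Reactants: 25 ring B diol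
Product: 26 (2S,4aR,8aR,8Z)-8-[2-(tert-butyldimethylsilyloxy)ethylidene]-2-(4-methoxyphenyl)-4a-methylhexahydro-4H-benzo[d][1,3]dioxine (cis-fused; aryl equatorial)
Conditions: 4-methoxybenzaldehyde dimethyl acetal, PPTS (cat.), 5 Å sieves, CH2Cl2, rt
Reagents that add atoms: 4-methoxybenzaldehyde dimethyl acetal COc1ccc(cc1)C(OC)OC
Why: Transacetalisation as in step 12; the cis diol with axial C6 oxygen gives the unstrained cis-fused acetal.

Step 17
Reactants: 26 ring B silyl ether acetal
Product: 27 (2Z)-2-[(2S,4aR,8aR)-2-(4-methoxyphenyl)-4a-methylhexahydro-4H-benzo[d][1,3]dioxin-8-ylidene]ethanol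
Conditions: TBAF, THF, 0 °C
Reagents that add atoms: none
Why: Fluoride cleavage of the primary silyl ether.

Step 18
Reactants: 27 ring B allylic alcohol
Product: 28 (2S,4aR,8aR,8Z)-8-(2-bromoethylidene)-2-(4-methoxyphenyl)-4a-methylhexahydro-4H-benzo[d][1,3]dioxine
Conditions: CBr4, PPh3, 2,6-lutidine, CH2Cl2, −20 °C
Reagents that add atoms: carbon tetrabromide BrC(Br)(Br)Br
Why: Appel bromination as in step 14.

Step 19
Reactants: 28 ring B allylic bromide
Product: 29 (2S,4aR,8aR,8Z)-2-(4-methoxyphenyl)-4a-methyl-8-[2-(phenylsulfonyl)ethylidene]hexahydro-4H-benzo[d][1,3]dioxine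
Conditions: PhSO2Na, DMF, rt
Reagents that add atoms: sodium benzenesulfinate [Na+].[O-]S(=O)c1ccccc1
Why: SN2 S-alkylation of the sulfinate at the primary allylic carbon.

Step 20
Reactants: 29 ring B allyl sulfone; 24 ring A allylic bromide
Product: 31 coupled sulfone in which the ring A acetal and the ring B acetal are joined C8=CH–CH2–CH(SO2Ph)–CH=C8′ (C8 in ring A, C8′ in ring B; both alkenes Z; mixture at the sulfone carbon), via lithiated sulfone 30 (not isolated)
Conditions: n-BuLi, THF, −78 °C; then 24, −78 to −20 °C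
Reagents that add atoms: none
Why: Biellmann-type alkylation: the allyl sulfone carbanion is alkylated at its alpha carbon by the primary allylic bromide (SN2), which forms the central C–C bond; no ketone or aldehyde is present to compete as an acid or electrophile.

Step 21
Reactants: 31 coupled sulfone
Product: 32 bis-acetal in which the ring A acetal (2S,4aS,8aR) and the ring B acetal (2S,4aR,8aR) are joined C8=CH–CH2–CH2–CH=C8′ (both alkenes Z)
Conditions: Pd(dppf)Cl2 (5 mol %), LiBHEt3, THF, 0 °C
Reagents that add atoms: none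
Why: Palladium-catalysed reductive desulfonylation: zerovalent palladium ionises the allylic sulfone and hydride goes to the less substituted allyl terminus, restoring the trisubstituted exocyclic alkene, whose geometry should hold because syn–anti exchange would need palladium sigma-bonded at the ring carbon.

Step 22
Reactants: 32 bis-acetal
Product: 33 diol bis-PMB ether: ring A (1S,6R) and ring B (1R,6R) 1-(hydroxymethyl)-1-methyl-6-(4-methoxybenzyloxy)cyclohexanes joined C5=CH–CH2–CH2–CH=C5′ (both Z)
Conditions: i-Bu2AlH, CH2Cl2, −78 to 0 °C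
Reagents that add atoms: none
Why: Reductive opening of both p-methoxybenzylidene acetals: aluminium binds the less hindered primary oxygen and that C–O bond is cleaved, which leaves PMB on the secondary C6 oxygen and frees the primary alcohol.

Step 23
Reactants: 33 diol bis-PMB ether
Product: 34 dialdehyde bis-PMB ether: ring A (1R,6R) and ring B (1S,6R) 6-(4-methoxybenzyloxy)-1-methylcyclohexane-1-carbaldehydes joined as in 33
Conditions: Dess–Martin periodinane, NaHCO3, CH2Cl2, 0 °C to rt
Reagents that add atoms: none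
Why: Dess–Martin oxidation of the two neopentyl primary alcohols to aldehydes that have no alpha hydrogen.

Step 24
Reactants: 34 dialdehyde bis-PMB ether; 35 allylmagnesium bromide
Product: 36 bis(homoallylic alcohol): each C1 carries CH(OH)CH2CH=CH2 (ring A 1S,6R; ring B 1R,6R; mixture at the two new carbinol carbons)
Conditions: allylmagnesium bromide (2.5 equiv in all, one allyl group per aldehyde), THF, −78 °C; then H2O
Reagents that add atoms: allylmagnesium bromide C=CC[Mg]Br
Why: Twofold Grignard addition in which each of the two aldehydes takes up one allyl group, so two equivalents of 35 are consumed (the second is the reagent entered above); allylmagnesium bromide adds cleanly to neopentyl aldehydes and has no alpha/gamma ambiguity, unlike a prenyl metal, and the two carbinol centres are oxidised away in step 26.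

Step 25
Reactants: 36 bis(homoallylic alcohol); 37 2-methyl-2-butene
Product: 38 bis(prenyl carbinol): each C1 carries CH(OH)CH2CH=C(CH3)2 (same ring configurations; mixture at the carbinol carbons)
Conditions: second-generation Grubbs catalyst (5 mol %), 2-methyl-2-butene (excess), CH2Cl2, 40 °C
Reagents that add atoms: none
Why: Olefin cross-metathesis of the two terminal alkenes with excess 2-methyl-2-butene turns each allyl into prenyl, while the trisubstituted exocyclic alkenes are too hindered to take part.

Step 26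
Reactants: 38 bis(prenyl carbinol)
Product: 39 bis-PMB ether of the target (ring A 1R,6R; ring B 1S,6R)
Conditions: Dess–Martin periodinane, NaHCO3, CH2Cl2, 0 °C
Reagents that add atoms: none
Why: Dess–Martin oxidation of the hindered secondary alcohols to the beta,gamma-unsaturated ketones under buffered conditions that should not move the prenyl alkene into conjugation.

Step 27
Reactants: 39 bis-PMB ether of the target
Product: 40 CNP0297042.3 (ring A 1R,6R; ring B 1S,6R; both alkylidenes Z)
Conditions: DDQ, CH2Cl2/pH 7 buffer, 0 °C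
Reagents that add atoms: none
Why: Oxidative cleavage of the two PMB ethers by DDQ through the benzylic oxocarbenium ion, near neutral, so neither retro-aldol nor alkene migration in the beta-hydroxy prenyl ketones is expected.

**Compound list**

1 | 2-methylallylmagnesium chloride | CC(=C)C[Mg]Cl | starting material
2 | 1-bromo-3-chloropropane | ClCCCBr | starting material
3 | 6-chloro-2-methylhex-1-ene | C=C(C)CCCCCl | intermediate
4 | 6-iodo-2-methylhex-1-ene | C=C(C)CCCCI | intermediate
5 | (5-methylhex-5-en-1-yl)triphenylphosphonium iodide | C=C(C)CCCC[P+](c1ccccc1)(c1ccccc1)c1ccccc1.[I-] | intermediate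
6 | (tert-butyldimethylsilyloxy)acetaldehyde | O=CCO[Si](C)(C)C(C)(C)C | starting material
7 | (5-methylhex-5-en-1-ylidene)triphenylphosphorane | C=C(C)CCCC=P(c1ccccc1)(c1ccccc1)c1ccccc1 | intermediate
8 | (1-iodo-5-methylhex-5-en-1-yl)triphenylphosphonium iodide | C=C(C)CCCC(I)[P+](c1ccccc1)(c1ccccc1)c1ccccc1.[I-] | intermediate
9 | (1-iodo-5-methylhex-5-en-1-ylidene)triphenylphosphorane | C=C(C)CCCC(I)=P(c1ccccc1)(c1ccccc1)c1ccccc1 | intermediate
10 | tert-butyl{[(2Z)-3-iodo-7-methylocta-2,7-dien-1-yl]oxy}dimethylsilane | C=C(C)CCC/C(I)=C/CO[Si](C)(C)C(C)(C)C | intermediate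
11 | 9-[(6Z)-8-(tert-butyldimethylsilyloxy)-6-iodo-2-methyloct-6-en-1-yl]-9-borabicyclo[3.3.1]nonane | C(C(C)CCC/C(I)=C/CO[Si](C)(C)C(C)(C)C)B1C2CCCC1CCC2 | intermediate
12 | (6Z)-8-(tert-butyldimethylsilyloxy)-6-iodo-2-methyloct-6-en-1-ol, racemic at C2 | OCC(C)CCC/C(I)=C/CO[Si](C)(C)C(C)(C)C | intermediate
13 | lithium alkoxide of 12 | [Li]OCC(C)CCC/C(I)=C/CO[Si](C)(C)C(C)(C)C | intermediate
14 | lithium (6E)-8-(tert-butyldimethylsilyloxy)-6-lithio-2-methyloct-6-en-1-olate | [Li]OCC(C)CCC/C([Li])=C/CO[Si](C)(C)C(C)(C)C | intermediate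
15 | (2Z)-4-(tert-butyldimethylsilyloxy)-2-(5-hydroxy-4-methylpentyl)but-2-enal, racemic | OCC(C)CCC/C(C=O)=C/CO[Si](C)(C)C(C)(C)C | intermediate
16 | (6Z)-6-formyl-2-methyl-8-(tert-butyldimethylsilyloxy)oct-6-enal, racemic at C2 | O=CC(C)CCC/C(C=O)=C/CO[Si](C)(C)C(C)(C)C | intermediate
17 | (1R,6S)-5-[(Z)-2-(tert-butyldimethylsilyloxy)ethylidene]-6-hydroxy-1-methylcyclohexane-1-carbaldehyde; OH cis to formyl, trans to methyl | O=C[C@]1(C)CCC/C(=C/CO[Si](C)(C)C(C)(C)C)[C@@H]1O | intermediate
18 | (1S,6R)-5-[(Z)-2-(tert-butyldimethylsilyloxy)ethylidene]-6-hydroxy-1-methylcyclohexane-1-carbaldehyde; enantiomer of 17 | O=C[C@@]1(C)CCC/C(=C/CO[Si](C)(C)C(C)(C)C)[C@H]1O | intermediate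
19 | (1S,6S)-5-[(Z)-2-(tert-butyldimethylsilyloxy)ethylidene]-1-(hydroxymethyl)-1-methylcyclohexan-6-ol; OH cis to CH2OH | OC[C@]1(C)CCC/C(=C/CO[Si](C)(C)C(C)(C)C)[C@@H]1O | intermediate
20 | (1S)-5-[(Z)-2-(tert-butyldimethylsilyloxy)ethylidene]-1-(hydroxymethyl)-1-methylcyclohexan-6-one | OC[C@]1(C)CCC/C(=C/CO[Si](C)(C)C(C)(C)C)C1=O | intermediate
21 | (1S,6R)-5-[(Z)-2-(tert-butyldimethylsilyloxy)ethylidene]-1-(hydroxymethyl)-1-methylcyclohexan-6-ol; OH cis to methyl (ring A) | OC[C@]1(C)CCC/C(=C/CO[Si](C)(C)C(C)(C)C)[C@H]1O | intermediate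
22 | (2S,4aS,8aR,8Z)-8-[2-(tert-butyldimethylsilyloxy)ethylidene]-2-(4-methoxyphenyl)-4a-methylhexahydro-4H-benzo[d][1,3]dioxine; trans-fused | COc1ccc(cc1)[C@H]1OC[C@]2(C)CCC/C(=C/CO[Si](C)(C)C(C)(C)C)[C@H]2O1 | intermediate
23 | (2Z)-2-[(2S,4aS,8aR)-2-(4-methoxyphenyl)-4a-methylhexahydro-4H-benzo[d][1,3]dioxin-8-ylidene]ethanol | COc1ccc(cc1)[C@H]1OC[C@]2(C)CCC/C(=C/CO)[C@H]2O1 | intermediate
24 | (2S,4aS,8aR,8Z)-8-(2-bromoethylidene)-2-(4-methoxyphenyl)-4a-methylhexahydro-4H-benzo[d][1,3]dioxine | COc1ccc(cc1)[C@H]1OC[C@]2(C)CCC/C(=C/CBr)[C@H]2O1 | intermediate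
25 | (1R,6R)-5-[(Z)-2-(tert-butyldimethylsilyloxy)ethylidene]-1-(hydroxymethyl)-1-methylcyclohexan-6-ol; enantiomer of 19 (ring B) | OC[C@@]1(C)CCC/C(=C/CO[Si](C)(C)C(C)(C)C)[C@H]1O | intermediate
26 | (2S,4aR,8aR,8Z)-8-[2-(tert-butyldimethylsilyloxy)ethylidene]-2-(4-methoxyphenyl)-4a-methylhexahydro-4H-benzo[d][1,3]dioxine; cis-fused | COc1ccc(cc1)[C@H]1OC[C@@]2(C)CCC/C(=C/CO[Si](C)(C)C(C)(C)C)[C@H]2O1 | intermediate
27 | (2Z)-2-[(2S,4aR,8aR)-2-(4-methoxyphenyl)-4a-methylhexahydro-4H-benzo[d][1,3]dioxin-8-ylidene]ethanol | COc1ccc(cc1)[C@H]1OC[C@@]2(C)CCC/C(=C/CO)[C@H]2O1 | intermediate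
28 | (2S,4aR,8aR,8Z)-8-(2-bromoethylidene)-2-(4-methoxyphenyl)-4a-methylhexahydro-4H-benzo[d][1,3]dioxine | COc1ccc(cc1)[C@H]1OC[C@@]2(C)CCC/C(=C/CBr)[C@H]2O1 | intermediate
29 | (2S,4aR,8aR,8Z)-2-(4-methoxyphenyl)-4a-methyl-8-[2-(phenylsulfonyl)ethylidene]hexahydro-4H-benzo[d][1,3]dioxine | COc1ccc(cc1)[C@H]1OC[C@@]2(C)CCC/C(=C/CS(=O)(=O)c3ccccc3)[C@H]2O1 | intermediate
30 | alpha-lithio derivative of sulfone 29 | COc1ccc(cc1)[C@H]1OC[C@@]2(C)CCC/C(=C/C([Li])S(=O)(=O)c3ccccc3)[C@H]2O1 | intermediate
31 | coupled sulfone: ring A acetal (2S,4aS,8aR) and ring B acetal (2S,4aR,8aR) joined C8=CH–CH2–CH(SO2Ph)–CH=C8′, both Z, mixture at the sulfone carbon | COc1ccc(cc1)[C@H]1OC[C@]2(C)CCC/C(=C/CC(S(=O)(=O)c3ccccc3)/C=C3/CCC[C@]4(C)CO[C@H](c5ccc(OC)cc5)O[C@H]34)[C@H]2O1 | intermediate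
32 | bis-acetal: ring A acetal (2S,4aS,8aR) and ring B acetal (2S,4aR,8aR) joined C8=CH–CH2–CH2–CH=C8′, both Z | COc1ccc(cc1)[C@H]1OC[C@]2(C)CCC/C(=C/CC/C=C3/CCC[C@]4(C)CO[C@H](c5ccc(OC)cc5)O[C@H]34)[C@H]2O1 | intermediate
33 | diol bis-PMB ether: ring A (1S,6R), ring B (1R,6R); C1 CH2OH, C6 OPMB; rings joined C5=CH–CH2–CH2–CH=C5′, both Z | OC[C@]1(C)CCC/C(=C/CC/C=C2/CCC[C@](C)(CO)[C@@H]2OCc2ccc(OC)cc2)[C@H]1OCc1ccc(OC)cc1 | intermediate
34 | dialdehyde bis-PMB ether: ring A (1R,6R), ring B (1S,6R); C1 CHO, C6 OPMB | O=C[C@]1(C)CCC/C(=C/CC/C=C2/CCC[C@](C)(C=O)[C@@H]2OCc2ccc(OC)cc2)[C@H]1OCc1ccc(OC)cc1 | intermediate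
35 | allylmagnesium bromide | C=CC[Mg]Br | starting material
36 | bis(homoallylic alcohol): ring A (1S,6R), ring B (1R,6R); C1 CH(OH)CH2CH=CH2, mixture at the carbinol carbons | C=CCC(O)[C@]1(C)CCC/C(=C/CC/C=C2/CCC[C@](C)(C(O)CC=C)[C@@H]2OCc2ccc(OC)cc2)[C@H]1OCc1ccc(OC)cc1 | intermediate
37 | 2-methyl-2-butene | CC=C(C)C | starting material
38 | bis(prenyl carbinol): ring A (1S,6R), ring B (1R,6R); C1 CH(OH)CH2CH=C(CH3)2, mixture at the carbinol carbons | CC(C)=CCC(O)[C@]1(C)CCC/C(=C/CC/C=C2/CCC[C@](C)(C(O)CC=C(C)C)[C@@H]2OCc2ccc(OC)cc2)[C@H]1OCc1ccc(OC)cc1 | intermediate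
39 | bis-PMB ether of the target: ring A (1R,6R), ring B (1S,6R) | CC(C)=CCC(=O)[C@]1(C)CCC/C(=C/CC/C=C2/CCC[C@](C)(C(=O)CC=C(C)C)[C@@H]2OCc2ccc(OC)cc2)[C@H]1OCc1ccc(OC)cc1 | intermediate
40 | CNP0297042.3: ring A (1R,6R), ring B (1S,6R), both alkylidenes Z | CC(C)=CCC(=O)[C@]1(C)CCC/C(=C/CC/C=C2/CCC[C@](C)(C(=O)CC=C(C)C)[C@@H]2O)[C@H]1O | target

**Step count**

Total steps: 27. Longest linear sequence: 21 steps (1–7, 9–14, 20–27).

**Steps most likely to fail**

1. Step 7 (and, with the other catalyst, step 8). The alpha-branched enamine may form as a mixture of geometries or react with poor facial control, which lowers the stereochemical purity at C1. The amine may also pass through the dienamine of the enal and scramble the Z alkene. Leakage through the other hydrogen-bonded chair (oxygen equatorial, as in dialdehydes that lack the alkylidene) does not harm ring A, because C6 is reset in steps 10 and 11. Fallback for ring A, from 16 to 20: the closure is run with the racemic catalyst (both threonine enantiomers) to give the racemic hydroxy aldehydes F1 (both diastereomers). NaBH4 reduces these to the racemic diols F2, and MnO2 oxidises them to a single racemic enone F3, because C6 is erased. F3 is resolved by preparative chromatography on a chiral stationary phase; its (1S) enantiomer is 20, and step 11 then sets C6 as in the main route.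

2. Step 8. Here both centres of ring B must come from the aldol, so closure through the equatorial-oxygen chair would put the hydroxyl cis to methyl with no later correction. Fallback, from 16 to 25: in that case the O-tert-butylthreonine enantiomer of step 8 still sets C1 and should deliver the (1S,6S) hydroxy aldehyde F4. Pinnick oxidation (NaClO2, NaH2PO4, 2-methyl-2-butene) gives the hydroxy acid F5, TMSCHN2 gives the methyl ester F6, and Dess–Martin oxidation gives the keto ester F7. NaBH4 in MeOH at −40 °C should add hydride anti to the axial ester group, as in 2-alkyl-2-alkoxycarbonylcyclohexanones, to give the cis hydroxy ester F8. LiAlH4 then reduces the ester to diol 25.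

3. Step 21. Hydride may be delivered to the ring terminus of the allylpalladium intermediate, moving the alkene into the ring, or the Z geometry may be lost. Fallback, from 27 to 32: the sulfone is avoided. Alcohol 27 is converted to the allylic chloride F9 (PPh3, CCl4, 2,6-lutidine), and reactive barium (BaI2, lithium biphenylide, THF, −78 °C) turns F9 into the allylbarium chloride F10. Allylic barium reagents couple with allylic bromides at the alpha carbon with retention of alkene geometry, so F10 and bromide 24 should give 32 directly, and steps 18 to 21 fall away.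

**Further compounds**

F1 | step 7 | racemic 5-[(Z)-2-(tert-butyldimethylsilyloxy)ethylidene]-6-hydroxy-1-methylcyclohexane-1-carbaldehyde, both diastereomers | O=CC1(C)CCC/C(=C/CO[Si](C)(C)C(C)(C)C)C1O
F2 | step 7 | racemic 5-[(Z)-2-(tert-butyldimethylsilyloxy)ethylidene]-1-(hydroxymethyl)-1-methylcyclohexan-6-ol, both diastereomers | OCC1(C)CCC/C(=C/CO[Si](C)(C)C(C)(C)C)C1O
F3 | step 7 | racemic 5-[(Z)-2-(tert-butyldimethylsilyloxy)ethylidene]-1-(hydroxymethyl)-1-methylcyclohexan-6-one | OCC1(C)CCC/C(=C/CO[Si](C)(C)C(C)(C)C)C1=O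
F4 | step 8 | (1S,6S)-5-[(Z)-2-(tert-butyldimethylsilyloxy)ethylidene]-6-hydroxy-1-methylcyclohexane-1-carbaldehyde | O=C[C@@]1(C)CCC/C(=C/CO[Si](C)(C)C(C)(C)C)[C@@H]1O
F5 | step 8 | (1S,6S)-5-[(Z)-2-(tert-butyldimethylsilyloxy)ethylidene]-6-hydroxy-1-methylcyclohexane-1-carboxylic acid | OC(=O)[C@@]1(C)CCC/C(=C/CO[Si](C)(C)C(C)(C)C)[C@@H]1O
F6 | step 8 | methyl (1S,6S)-5-[(Z)-2-(tert-butyldimethylsilyloxy)ethylidene]-6-hydroxy-1-methylcyclohexane-1-carboxylate | COC(=O)[C@@]1(C)CCC/C(=C/CO[Si](C)(C)C(C)(C)C)[C@@H]1O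
F7 | step 8 | methyl (1S)-5-[(Z)-2-(tert-butyldimethylsilyloxy)ethylidene]-1-methyl-6-oxocyclohexane-1-carboxylate | COC(=O)[C@@]1(C)CCC/C(=C/CO[Si](C)(C)C(C)(C)C)C1=O
F8 | step 8 | methyl (1S,6R)-5-[(Z)-2-(tert-butyldimethylsilyloxy)ethylidene]-6-hydroxy-1-methylcyclohexane-1-carboxylate, OH cis to ester | COC(=O)[C@@]1(C)CCC/C(=C/CO[Si](C)(C)C(C)(C)C)[C@H]1O
F9 | step 21 | (2S,4aR,8aR,8Z)-8-(2-chloroethylidene)-2-(4-methoxyphenyl)-4a-methylhexahydro-4H-benzo[d][1,3]dioxine | COc1ccc(cc1)[C@H]1OC[C@@]2(C)CCC/C(=C/CCl)[C@H]2O1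
F10 | step 21 | allylbarium chloride derived from F9 | COc1ccc(cc1)[C@H]1OC[C@@]2(C)CCC/C(=C/C[Ba]Cl)[C@H]2O1
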